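**Retrosynthetic overview**

1. The decanoate is cut back to iridal (selective acylation of the primary alcohol); iridal comes from its dimethyl acetal / silyl ether by mild acid hydrolysis.
2. The (Z)-tetrasubstituted enal comes from an (E)-enol triflate by Negishi methylation; that triflate comes from a 1-acylcyclohexene by conjugate addition of the C3 chain and O-triflation of the enolate, which sets the ring CH centre and the alkene geometry together.
3. The acylcyclohexene comes from a cyclohexenyl triflate (Nozaki–Hiyama–Kishi coupling, oxidation); that triflate comes from a 4-hydroxy-enone by hydroxyl-directed conjugate methylation (quaternary carbon, CH3 cis to OH).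
4. The hydroxy-enone comes from a bromo-para-quinol and a farnesol-derived tetraene by hydroboration / B-alkyl Suzuki coupling and selective hydrogenation.
5. Key bond: the tertiary C–O bond, made by enantioselective para-hydroxylative dearomatization of 3-bromo-4-methylphenol. The only ring is the benzene ring of that phenol, carried through; no ring-forming step is needed.

Abbreviation: homofarnesyl = (3E,7E)-4,8,12-trimethyltrideca-3,7,11-trien-1-yl.

Assumption: the sense of induction of the new catalyst in the first step cannot be predicted with certainty; the (R,R)-catalyst is written, and its mirror image (from the other ethyl lactate) is used if that one proves to give the (S)-quinol.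

**Route**

Step 1
Reactants: 1 3-bromo-4-methylphenol
Product: 2 (S)-3-bromo-4-hydroxy-4-methylcyclohexa-2,5-dien-1-one
Conditions: (R,R)-2,2'-[(2-iodo-1,3-phenylene)bis(oxy)]bis[N-(2,6-diisopropylphenyl)propanamide] (10 mol %), mCPBA (1.3 equiv), MeCN/H2O 4:1, 0 °C
Reagents that add atoms: water, O
Why: Proposed new method: mCPBA oxidizes the iodoarene to a trivalent iodine species that takes up the phenol as an aryloxy ligand (associative path in aqueous MeCN), the two lactamide arms fold over iodine through N–H···O hydrogen bonds into a C2-symmetric pocket whose 2,6-diisopropylanilide walls force the C–Br bond out of the pocket so that only one face of C4 is open, and water attacks C4 on that face as the iodoarene leaves from oxygen (SN2'-type), which makes the tertiary C–O bond and the (S) carbinol centre and cannot rearomatize because C4 carries the methyl group; closest known reaction type: chiral aryl iodide-catalysed oxidative (hydrative) dearomatization of phenols to quinols and spirolactones, where high enantioselectivity has relied on a substituent ortho to the phenol oxygen or a tethered nucleophile, not on a meta-halogen as the only differentiating group.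

Step 2
Reactants: 3 (2E,6E)-farnesol
Product: 4 (2E,6E)-farnesal
Conditions: PhI(OAc)2 (1.1 equiv), (2,2,6,6-tetramethylpiperidin-1-yl)oxyl (10 mol %), CH2Cl2, 0 °C → rt
Reagents that add atoms: none
Why: Oxoammonium (TEMPO-type) oxidation of a primary allylic alcohol stops at the enal and does not isomerize the 2,3-double bond.

Step 3
Reactants: 4 (2E,6E)-farnesal
Product: 5 (3E,7E)-4,8,12-trimethyltrideca-1,3,7,11-tetraene
Conditions: Ph3PCH3Br, KOtBu, THF, 0 °C → rt
Reagents that add atoms: methyltriphenylphosphonium bromide, C[P+](c1ccccc1)(c1ccccc1)c1ccccc1.[Br-]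
Why: Wittig methylenation of the enal gives the terminal 1,3-diene and leaves the (E)-trisubstituted alkenes as they are.

Step 4
Reactants: 5 (3E,7E)-4,8,12-trimethyltrideca-1,3,7,11-tetraene; 2 (S)-3-bromo-4-hydroxy-4-methylcyclohexa-2,5-dien-1-one
Product: 7 (S)-4-hydroxy-3-homofarnesyl-4-methylcyclohexa-2,5-dien-1-one, via homofarnesyl-9-BBN 6 (not isolated)
Conditions: 9-BBN, THF, 0 °C → rt; then 2, PdCl2(dppf) (5 mol %), aq K3PO4, THF/DMF, rt
Reagents that add atoms: none
Why: The bulky borane hydroborates only the terminal vinyl carbon of the diene (anti-Markovnikov), and the primary alkylborane then undergoes B-alkyl Suzuki–Miyaura coupling at the β-bromoenone C–Br bond without touching the carbinol stereocentre.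

Step 5
Reactants: 7 (S)-4-hydroxy-3-homofarnesyl-4-methylcyclohexa-2,5-dien-1-one
Product: 8 (S)-4-hydroxy-3-homofarnesyl-4-methylcyclohex-2-en-1-one
Conditions: H2 (1 atm), RhCl(PPh3)3 (5 mol %), benzene, rt
Reagents that add atoms: none
Why: Homogeneous hydrogenation with RhCl(PPh3)3 reduces only the 1,2-disubstituted enone C=C of a cross-conjugated dienone and leaves the trisubstituted enone and the three trisubstituted chain alkenes.

Step 6
Reactants: 8 (S)-4-hydroxy-3-homofarnesyl-4-methylcyclohex-2-en-1-one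
Product: 10 (3S,4S)-4-hydroxy-3-homofarnesyl-3,4-dimethylcyclohex-1-en-1-yl trifluoromethanesulfonate, via aluminium enolate 9 (not isolated)
Conditions: AlMe3 (4 equiv), CH2Cl2, −78 → 0 °C; MeLi, THF, −78 °C; Comins' reagent, −78 → 0 °C
Reagents that add atoms: trimethylaluminium, C[Al](C)C; Comins' reagent [N-(5-chloropyridin-2-yl)-1,1,1-trifluoro-N-(trifluoromethylsulfonyl)methanesulfonamide], FC(F)(F)S(=O)(=O)N(c1ccc(Cl)cn1)S(=O)(=O)C(F)(F)F
Why: Hydroxyl-directed conjugate addition of AlMe3 (the known behaviour of para-quinols and 4-hydroxycyclohexenones): the aluminium alkoxide hands a methyl group to the neighbouring β-carbon on its own face through a cyclic transition state, so the new quaternary centre is (3S) with CH3 cis to O, and the enolate, formed only toward C2, is fixed as the enol triflate after activation with MeLi.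

Step 7
Reactants: 10 (3S,4S)-4-hydroxy-3-homofarnesyl-3,4-dimethylcyclohex-1-en-1-yl trifluoromethanesulfonate
Product: 11 1-[(3S,4S)-4-hydroxy-3-homofarnesyl-3,4-dimethylcyclohex-1-en-1-yl]-2,2-dimethoxyethan-1-ol (both epimers at the new carbinol carbon)
Conditions: anhydrous 2,2-dimethoxyacetaldehyde, CrCl2 (4 equiv), NiCl2 (2 mol %), DMF, rt
Reagents that add atoms: 2,2-dimethoxyacetaldehyde, COC(OC)C=O
Why: Nozaki–Hiyama–Kishi coupling (nickel-catalysed activation of the C–OTf bond, chromium-mediated addition to the aldehyde) tolerates the free tertiary alcohol, and the new carbinol centre is removed in the next step.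

Step 8
Reactants: 11 1-[(3S,4S)-4-hydroxy-3-homofarnesyl-3,4-dimethylcyclohex-1-en-1-yl]-2,2-dimethoxyethan-1-ol
Product: 12 1-[(3S,4S)-4-hydroxy-3-homofarnesyl-3,4-dimethylcyclohex-1-en-1-yl]-2,2-dimethoxyethan-1-one
Conditions: Dess–Martin periodinane (1.3 equiv), pyridine, CH2Cl2, 0 °C → rt
Reagents that add atoms: none
Why: Dess–Martin oxidation converts the secondary allylic alcohol into the enone while the tertiary alcohol, the acetal and the alkenes are inert.

Step 9
Reactants: 12 1-[(3S,4S)-4-hydroxy-3-homofarnesyl-3,4-dimethylcyclohex-1-en-1-yl]-2,2-dimethoxyethan-1-one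
Product: 14 (1E)-1-[(2R,3S,4S)-2-{3-[(tert-butyldimethylsilyl)oxy]propyl}-4-hydroxy-3-homofarnesyl-3,4-dimethylcyclohexylidene]-2,2-dimethoxyethyl trifluoromethanesulfonate, via magnesium enolate 13 (not isolated)
Conditions: TBSO(CH2)3Br, Mg, THF; then 12, CuBr·SMe2 (20 mol %), THF, −78 → −40 °C; Comins' reagent, −78 → 0 °C
Reagents that add atoms: (3-bromopropoxy)(tert-butyl)dimethylsilane (used as its Grignard reagent), BrCCCO[Si](C)(C)C(C)(C)C; Comins' reagent, FC(F)(F)S(=O)(=O)N(c1ccc(Cl)cn1)S(=O)(=O)C(F)(F)F
Why: Copper-catalysed conjugate addition of a Grignard reagent with O-triflation of the enolate: the alkyl group attacks the ring β-carbon axially on the face of the C4 alkoxide and anti to the pseudoaxial homofarnesyl group (the other axial path is blocked by the then axial C4 methyl), which sets the new CH centre as (2R), and because the 1-acylcyclohexene reacts in its s-trans form the enolate oxygen ends trans to that CH, giving the (E)-enol triflate.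

Step 10
Reactants: 14 (1E)-1-[(2R,3S,4S)-2-{3-[(tert-butyldimethylsilyl)oxy]propyl}-4-hydroxy-3-homofarnesyl-3,4-dimethylcyclohexylidene]-2,2-dimethoxyethyl trifluoromethanesulfonate
Product: 15 (1S,2S,3R,4Z)-3-{3-[(tert-butyldimethylsilyl)oxy]propyl}-4-(1,1-dimethoxypropan-2-ylidene)-2-homofarnesyl-1,2-dimethylcyclohexan-1-ol
Conditions: MeZnCl (3 equiv), Pd(PPh3)4 (5 mol %), THF, 50 °C
Reagents that add atoms: methylzinc chloride, C[Zn]Cl
Why: Negishi coupling of an enol triflate goes with retention of alkene geometry, so CH3 takes the place of OTf (trans to the ring CH) and the acetal carbon stays cis to it (Z).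

Step 11
Reactants: 15 (1S,2S,3R,4Z)-3-{3-[(tert-butyldimethylsilyl)oxy]propyl}-4-(1,1-dimethoxypropan-2-ylidene)-2-homofarnesyl-1,2-dimethylcyclohexan-1-ol
Product: 16 iridal [(2Z)-2-[(2R,3S,4S)-4-hydroxy-2-(3-hydroxypropyl)-3-homofarnesyl-3,4-dimethylcyclohexylidene]propanal]
Conditions: AcOH/THF/H2O 3:1:1, 35 °C
Reagents that add atoms: water, O
Why: Mild acid hydrolysis cleaves the allylic dimethyl acetal and the primary silyl ether without touching the alkene geometry, the tertiary alcohol or the polyene chain.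

Step 12
Reactants: 16 iridal
Product: 17 3-[(1R,2S,3S,6Z)-3-hydroxy-2-homofarnesyl-2,3-dimethyl-6-(1-oxopropan-2-ylidene)cyclohexyl]propyl decanoate
Conditions: decanoyl chloride (1.05 equiv), pyridine, CH2Cl2, −20 → 0 °C
Reagents that add atoms: decanoyl chloride, CCCCCCCCCC(=O)Cl
Why: Acylation with an acid chloride is far faster at the primary alcohol than at the hindered tertiary alcohol, so only the mono-decanoate forms.

**Compound list**

1 | 3-bromo-4-methylphenol | Cc1ccc(O)cc1Br | starting material
2 | (S)-3-bromo-4-hydroxy-4-methylcyclohexa-2,5-dien-1-one | O=C1C=C[C@](C)(O)C(Br)=C1 | intermediate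
3 | (2E,6E)-farnesol | OC/C=C(\C)CC/C=C(\C)CCC=C(C)C | starting material
4 | (2E,6E)-farnesal | O=C/C=C(\C)CC/C=C(\C)CCC=C(C)C | intermediate
5 | (3E,7E)-4,8,12-trimethyltrideca-1,3,7,11-tetraene | C=C/C=C(\C)CC/C=C(\C)CCC=C(C)C | intermediate
6 | 9-homofarnesyl-9-borabicyclo[3.3.1]nonane | B1(CC/C=C(\C)CC/C=C(\C)CCC=C(C)C)C2CCCC1CCC2 | intermediate (not isolated)
7 | (S)-4-hydroxy-3-homofarnesyl-4-methylcyclohexa-2,5-dien-1-one | O=C1C=C[C@](C)(O)C(CC/C=C(\C)CC/C=C(\C)CCC=C(C)C)=C1 | intermediate
8 | (S)-4-hydroxy-3-homofarnesyl-4-methylcyclohex-2-en-1-one | O=C1CC[C@](C)(O)C(CC/C=C(\C)CC/C=C(\C)CCC=C(C)C)=C1 | intermediate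
9 | bis(dimethylaluminium) enolate-alkoxide of (3S,4S)-4-hydroxy-3-homofarnesyl-3,4-dimethylcyclohexan-1-one (C1=C2 enolate) | C[Al](C)OC1=C[C@](C)(CC/C=C(\C)CC/C=C(\C)CCC=C(C)C)[C@@](C)(O[Al](C)C)CC1 | intermediate (not isolated)
10 | (3S,4S)-4-hydroxy-3-homofarnesyl-3,4-dimethylcyclohex-1-en-1-yl trifluoromethanesulfonate | FC(F)(F)S(=O)(=O)OC1=C[C@](C)(CC/C=C(\C)CC/C=C(\C)CCC=C(C)C)[C@@](C)(O)CC1 | intermediate
11 | 1-[(3S,4S)-4-hydroxy-3-homofarnesyl-3,4-dimethylcyclohex-1-en-1-yl]-2,2-dimethoxyethan-1-ol (both carbinol epimers) | COC(OC)C(O)C1=C[C@](C)(CC/C=C(\C)CC/C=C(\C)CCC=C(C)C)[C@@](C)(O)CC1 | intermediate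
12 | 1-[(3S,4S)-4-hydroxy-3-homofarnesyl-3,4-dimethylcyclohex-1-en-1-yl]-2,2-dimethoxyethan-1-one | COC(OC)C(=O)C1=C[C@](C)(CC/C=C(\C)CC/C=C(\C)CCC=C(C)C)[C@@](C)(O)CC1 | intermediate
13 | bis(bromomagnesium) (E)-enolate-alkoxide of the conjugate adduct of 12 | CC(C)(C)[Si](C)(C)OCCC[C@@H]1/C(=C(/O[Mg]Br)C(OC)OC)CC[C@](C)(O[Mg]Br)[C@@]1(C)CC/C=C(\C)CC/C=C(\C)CCC=C(C)C | intermediate (not isolated)
14 | (1E)-1-[(2R,3S,4S)-2-{3-[(tert-butyldimethylsilyl)oxy]propyl}-4-hydroxy-3-homofarnesyl-3,4-dimethylcyclohexylidene]-2,2-dimethoxyethyl trifluoromethanesulfonate | CC(C)(C)[Si](C)(C)OCCC[C@@H]1/C(=C(/OS(=O)(=O)C(F)(F)F)C(OC)OC)CC[C@](C)(O)[C@@]1(C)CC/C=C(\C)CC/C=C(\C)CCC=C(C)C | intermediate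
15 | (1S,2S,3R,4Z)-3-{3-[(tert-butyldimethylsilyl)oxy]propyl}-4-(1,1-dimethoxypropan-2-ylidene)-2-homofarnesyl-1,2-dimethylcyclohexan-1-ol | CC(C)(C)[Si](C)(C)OCCC[C@@H]1/C(=C(/C)C(OC)OC)CC[C@](C)(O)[C@@]1(C)CC/C=C(\C)CC/C=C(\C)CCC=C(C)C | intermediate
16 | iridal, (2Z)-2-[(2R,3S,4S)-4-hydroxy-2-(3-hydroxypropyl)-3-homofarnesyl-3,4-dimethylcyclohexylidene]propanal | OCCC[C@@H]1/C(=C(/C)C=O)CC[C@](C)(O)[C@@]1(C)CC/C=C(\C)CC/C=C(\C)CCC=C(C)C | intermediate
17 | 3-[(1R,2S,3S,6Z)-3-hydroxy-2-homofarnesyl-2,3-dimethyl-6-(1-oxopropan-2-ylidene)cyclohexyl]propyl decanoate | CCCCCCCCCC(=O)OCCC[C@@H]1/C(=C(/C)C=O)CC[C@](C)(O)[C@@]1(C)CC/C=C(\C)CC/C=C(\C)CCC=C(C)C | target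

**Step count and risks**

Total: 12 steps. Longest linear sequence: 11 steps (from 3 through steps 2 to 12); 10 steps from 1.

The three steps most likely to fail:

Step 1, the proposed new dearomatization. The catalyst may give low enantioselectivity with only a meta-bromine to differentiate the faces, and oxidation at the free ortho positions may compete. The fallback uses known chemistry and sets out from 1: oxidation with stoichiometric PhI(OAc)2 in MeCN/H2O at 0 °C gives racemic 3-bromo-4-hydroxy-4-methylcyclohexa-2,5-dien-1-one F1. Preparative supercritical-fluid chromatography on a cellulose tris(3,5-dimethylphenylcarbamate) phase separates the enantiomers. The unwanted (R)-3-bromo-4-hydroxy-4-methylcyclohexa-2,5-dien-1-one F2 is discarded, and the (S)-enantiomer is 2, where the fallback rejoins the route.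

Step 6, the directed methylation that builds the quaternary carbon next to the fully substituted carbinol. The β-carbon is hindered, so the reaction may be slow or go by 1,2-addition. The fallback sets out from 8 and replaces substrate direction by catalyst control:
- Me3SiCl and imidazole give (S)-3-homofarnesyl-4-methyl-4-(trimethylsilyloxy)cyclohex-2-en-1-one F3.
- Copper-catalysed asymmetric conjugate addition of AlMe3 follows (copper thiophene-2-carboxylate, 5 mol %, with a BINOL-derived N,N-bis(1-phenylethyl)phosphoramidite ligand of the enantiomer that places CH3 cis to the silyloxy group, Et2O, −30 °C). It gives the dimethylaluminium enolate of (3S,4S)-3-homofarnesyl-3,4-dimethyl-4-(trimethylsilyloxy)cyclohexan-1-one F4.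
- MeLi and Comins' reagent convert this into (3S,4S)-3-homofarnesyl-3,4-dimethyl-4-(trimethylsilyloxy)cyclohex-1-en-1-yl trifluoromethanesulfonate F5.
- Aqueous citric acid in THF removes the silyl group and returns the route to 10.

Step 9, the conjugate addition with enolate triflation. The β-carbon is neopentyl-like, the α-keto acetal invites 1,2-addition by the Grignard reagent, and the enolate geometry rests on the s-trans preference of the acylcyclohexene; the geometry of 14 should be checked by NOE. The fallback sets out from 12 and replaces the organocopper by a radical conjugate addition. Tris[3-(tert-butyldimethylsilyloxy)propyl]borane (from allyl tert-butyldimethylsilyl ether and BH3·SMe2) with a trace of air in THF adds its primary alkyl radical to the ring β-carbon, with the same facial preference. The resulting α-keto radical is captured on oxygen as the boron enolate (1E)-1-[(2R,3S,4S)-2-{3-[(tert-butyldimethylsilyl)oxy]propyl}-4-hydroxy-3-homofarnesyl-3,4-dimethylcyclohexylidene]-2,2-dimethoxyethyl bis{3-[(tert-butyldimethylsilyl)oxy]propyl}borinate F6. MeLi and then Comins' reagent in the same flask convert F6 into 14, where the route continues.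

**Further compounds**

F1 | step 1 | racemic 3-bromo-4-hydroxy-4-methylcyclohexa-2,5-dien-1-one | O=C1C=CC(C)(O)C(Br)=C1
F2 | step 1 | (R)-3-bromo-4-hydroxy-4-methylcyclohexa-2,5-dien-1-one | O=C1C=C[C@@](C)(O)C(Br)=C1
F3 | step 6 | (S)-3-homofarnesyl-4-methyl-4-(trimethylsilyloxy)cyclohex-2-en-1-one | O=C1CC[C@](C)(O[Si](C)(C)C)C(CC/C=C(\C)CC/C=C(\C)CCC=C(C)C)=C1
F4 | step 6 | dimethylaluminium enolate of (3S,4S)-3-homofarnesyl-3,4-dimethyl-4-(trimethylsilyloxy)cyclohexan-1-one | C[Al](C)OC1=C[C@](C)(CC/C=C(\C)CC/C=C(\C)CCC=C(C)C)[C@@](C)(O[Si](C)(C)C)CC1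
F5 | step 6 | (3S,4S)-3-homofarnesyl-3,4-dimethyl-4-(trimethylsilyloxy)cyclohex-1-en-1-yl trifluoromethanesulfonate | FC(F)(F)S(=O)(=O)OC1=C[C@](C)(CC/C=C(\C)CC/C=C(\C)CCC=C(C)C)[C@@](C)(O[Si](C)(C)C)CC1
F6 | step 9 | (1E)-1-[(2R,3S,4S)-2-{3-[(tert-butyldimethylsilyl)oxy]propyl}-4-hydroxy-3-homofarnesyl-3,4-dimethylcyclohexylidene]-2,2-dimethoxyethyl bis{3-[(tert-butyldimethylsilyl)oxy]propyl}borinate | CC(C)(C)[Si](C)(C)OCCC[C@@H]1/C(=C(/OB(CCCO[Si](C)(C)C(C)(C)C)CCCO[Si](C)(C)C(C)(C)C)C(OC)OC)CC[C@](C)(O)[C@@]1(C)CC/C=C(\C)CC/C=C(\C)CCC=C(C)C
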